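Each pyran ring (ring C) is opened at O1–C8a and C3–C4. The step exploits two features: C3 lies between oxygenated carbons, so it can be a 1,3-dithiane carbanion (masked carbonyl) carrying the (R)-C2 carbinol and ring B; and C4 is ortho to C8a on ring A. The O,C-dianion is acylated at C3 by a ring-A 2-fluorobenzoate (C4); the new C4 ketone activates C8a–F, and the C2 alkoxide closes the ring by SNAr in the same flask. Two carbonyl carbons are joined by polarity reversal. Later steps set C4 and C3, epimerise C4 in one half, and join the halves at C6 by Suzuki coupling.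

Key step: step 5

Remark: flavan numbering is used (O1, C2, C3, C4, C4a, C5 to C8, C8a; ring A benzo, ring B 2-aryl, ring C pyran). The target is read as the C6–C6' dimer of a (2R,3R,4R) and a (2R,3R,4S) 7,8,4'-trihydroxyflavan-3,4-diol. Compounds 1, 5 and 6 are taken as commercial.

Step 1
Reactants: 1 3-fluorocatechol (3-fluorobenzene-1,2-diol)
Product: 2 1,2-bis(benzyloxy)-3-fluorobenzene
Conditions: BnBr, K2CO3, DMF, rt
Reagents that add atoms: benzyl bromide, BrCc1ccccc1
Why: Williamson ether synthesis on both phenols of the catechol should proceed cleanly because fluoride on an unactivated ring is inert to carbonate, and no stereocentre is involved.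

Step 2
Reactants: 2 1,2-bis(benzyloxy)-3-fluorobenzene
Product: 4 methyl 3,4-bis(benzyloxy)-2-fluorobenzoate, via aryllithium 3 (not isolated)
Conditions: s-BuLi, THF, −78 °C; then cannulation into ClCO2Me, THF, −78 °C
Reagents that add atoms: methyl chloroformate, COC(Cl)=O
Why: Fluorine-directed ortho-lithiation (the C–H next to fluorine is the most acidic ring position and should be removed faster at −78 °C than the benzylic ether CH2) followed by acylation of the aryllithium with the chloroformate under inverse addition should give the 2-fluorobenzoate regioselectively.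

Step 3
Reactants: 5 1,3-dithiane; 6 methyl 4-(benzyloxy)benzoate
Product: 8 [4-(benzyloxy)phenyl](1,3-dithian-2-yl)methanone, via 2-lithio-1,3-dithiane 7 (not isolated)
Conditions: n-BuLi (2.2 equiv, with 2.2 equiv of 5), THF, −30 °C; then 6, −78 °C → rt
Reagents that add atoms: none
Why: Corey–Seebach acylation of 2-lithio-1,3-dithiane by an ester should stop at the ketone because the acidic 2-acyl-dithiane product is deprotonated by the second equivalent of the reagent.

Step 4
Reactants: 8 [4-(benzyloxy)phenyl](1,3-dithian-2-yl)methanone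
Product: 9 (R)-[4-(benzyloxy)phenyl](1,3-dithian-2-yl)methanol
Conditions: RuCl[(S,S)-TsDPEN](p-cymene) (cat.), HCO2H/Et3N (5:2), DMF, 40 °C
Reagents that add atoms: none
Why: Noyori–Ikariya asymmetric transfer hydrogenation of an aryl ketone should set C2 by catalyst control, the (S,S) catalyst delivering hydride in the facial sense that gives (S)-1-phenylethanol from acetophenone, which here is named (R) because the dithianyl carbon outranks the aryl carbon.

Step 5
Reactants: 9 (R)-[4-(benzyloxy)phenyl](1,3-dithian-2-yl)methanol; 4 methyl 3,4-bis(benzyloxy)-2-fluorobenzoate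
Product: 12 (2R)-7,8-bis(benzyloxy)-2-[4-(benzyloxy)phenyl]spiro[chromane-3,2'-[1,3]dithian]-4-one, via dilithiated carbinol 10 (not isolated), via lithium keto alkoxide 11 (not isolated)
Conditions: n-BuLi (2.1 equiv), THF, −30 °C; then 4, −78 → 0 °C
Reagents that add atoms: none
Why: n-BuLi removes the O–H and then the dithiane C–H of 9, and the 2-dithianyl carbanion (an acyl-anion equivalent for C3) adds to the ester carbonyl of 4 and expels methoxide, so that two carbonyl-type carbons are joined as the C3–C4 bond. The aryl ketone thus formed activates the ortho C8a–F bond, and the lithium alkoxide on C2 attacks C8a through a Meisenheimer adduct and expels fluoride, which makes the O1–C8a bond and closes ring C in a 6-exo addition–elimination (SNAr) mode. The closest known reactions are the Corey–Seebach acylation of 2-lithio-1,3-dithianes by esters and the SNAr closure of 2-fluorophenyl ketones carrying a 3-hydroxy group to chroman-4-ones. No stereocentre is created; C2 should keep its (R) configuration because it is never deprotonated and C3 of the product is quaternary, which rules out enolisation and retro-oxa-Michael opening. The step needs C-acylation to outrun O-acylation and the ring closure to outrun retro-aldol loss of the C2–C3 bond: the carbanion is by far the stronger nucleophile at −78 °C, and the ketone-activated fluoride lies within reach of the alkoxide for a six-membered closure below 0 °C.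

Step 6
Reactants: 12 (2R)-7,8-bis(benzyloxy)-2-[4-(benzyloxy)phenyl]spiro[chromane-3,2'-[1,3]dithian]-4-one
Product: 13 (2R,4R)-7,8-bis(benzyloxy)-2-[4-(benzyloxy)phenyl]spiro[chromane-3,2'-[1,3]dithian]-4-ol (4-OH cis to the 2-aryl group)
Conditions: NaBH4, THF/MeOH, −20 °C
Reagents that add atoms: none
Why: Borohydride reduction of the aryl ketone should set C4 by substrate control, hydride entering anti to the 2-aryl group as in flavanone reductions so that the 4-OH is cis to the aryl group (4R), which NOE analysis would have to confirm.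

Step 7
Reactants: 13 (2R,4R)-7,8-bis(benzyloxy)-2-[4-(benzyloxy)phenyl]spiro[chromane-3,2'-[1,3]dithian]-4-ol
Product: 14 (2R,4R)-7,8-bis(benzyloxy)-2-[4-(benzyloxy)phenyl]-4-hydroxychroman-3-one
Conditions: MeI (excess), CaCO3, MeCN/H2O (9:1), 40 °C; crude product used at once
Reagents that add atoms: water, O
Why: Alkylative dithioketal hydrolysis (S-methylation, loss of the sulfonium, capture of the thionium ion by water) under carbonate buffering should unmask the C3 ketone without the base or acid that would epimerise C2 or C4.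

Step 8
Reactants: 14 (2R,4R)-7,8-bis(benzyloxy)-2-[4-(benzyloxy)phenyl]-4-hydroxychroman-3-one
Product: 15 (2R,3R,4R)-7,8-bis(benzyloxy)-2-[4-(benzyloxy)phenyl]chromane-3,4-diol (2,3-cis-3,4-cis)
Conditions: LiBH(s-Bu)3 (3 equiv), THF, −78 °C
Reagents that add atoms: none
Why: Bulky-hydride reduction of the flavan-3-one should set C3 by substrate control, LiBH(s-Bu)3 attacking the face opposite the mutually cis 2-aryl and 4-hydroxy groups as in the known conversion of 2-arylchroman-3-ones into 2,3-cis alcohols, to give the all-cis (3R) diol.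

Step 9
Reactants: 15 (2R,3R,4R)-7,8-bis(benzyloxy)-2-[4-(benzyloxy)phenyl]chromane-3,4-diol
Product: 16 (2R,3R,4R)-7,8-bis(benzyloxy)-2-[4-(benzyloxy)phenyl]-6-bromochromane-3,4-diol
Conditions: NBS (1.05 equiv), MeCN, 0 °C, dark
Reagents that add atoms: N-bromosuccinimide, O=C1CCC(=O)N1Br
Why: Electrophilic aromatic bromination should occur at C6, which is para to O1 and ortho to the 7-benzyloxy group and hence the most activated open position, ring B having only one donor.

Step 10
Reactants: 16 (2R,3R,4R)-7,8-bis(benzyloxy)-2-[4-(benzyloxy)phenyl]-6-bromochromane-3,4-diol (one half of the material)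
Product: 17 (2R,3R,4S)-7,8-bis(benzyloxy)-2-[4-(benzyloxy)phenyl]-6-bromochromane-3,4-diol (2,3-cis-3,4-trans)
Conditions: p-TsOH·H2O (cat.), THF/H2O (4:1), 40 °C
Reagents that add atoms: water, O
Why: Acid-catalysed SN1 epimerisation at the benzylic C4 (cation stabilised by O1 and the 7-oxygen) should favour return of water anti to the 3-hydroxy and 2-aryl groups, the 2,3-cis-3,4-trans (4S) diol also being the more stable epimer as in the known melacacidin to isomelacacidin change, and unchanged 16 is recycled.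

Step 11
Reactants: 16 (2R,3R,4R)-7,8-bis(benzyloxy)-2-[4-(benzyloxy)phenyl]-6-bromochromane-3,4-diol (other half)
Product: 18 (2R,3R,4R)-7,8-bis(benzyloxy)-2-[4-(benzyloxy)phenyl]-6-(4,4,5,5-tetramethyl-1,3,2-dioxaborolan-2-yl)chromane-3,4-diol
Conditions: B2pin2, Pd(dppf)Cl2 (cat.), KOAc, 1,4-dioxane, 85 °C
Reagents that add atoms: bis(pinacolato)diboron, CC1(C)OB(OC1(C)C)B1OC(C)(C)C(C)(C)O1
Why: Miyaura borylation of the aryl bromide should tolerate the free secondary alcohols and benzyl ethers under the weak acetate base, and no stereocentre is touched.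

Step 12
Reactants: 17 (2R,3R,4S)-6-bromo diol; 18 (2R,3R,4R)-6-boronate diol
Product: 19 (2R,2'R,3R,3'R,4R,4'S)-7,7',8,8'-tetrakis(benzyloxy)-2,2'-bis[4-(benzyloxy)phenyl]-[6,6'-bichromane]-3,3',4,4'-tetrol
Conditions: Pd(OAc)2 (cat.), SPhos, K3PO4, THF/H2O (10:1), 60 °C
Reagents that add atoms: none
Why: Suzuki–Miyaura coupling with a bulky electron-rich phosphine should join the two ortho-alkoxy aryl partners at C6–C6', the biaryl having only two ortho substituents and so no stable axis, under basic conditions that leave the C4 carbinols untouched.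

Step 13
Reactants: 19 hexabenzyl ether of the dimer
Product: 20 (2R,2'R,3R,3'R,4R,4'S)-2,2'-bis(4-hydroxyphenyl)-[6,6'-bichromane]-3,3',4,4',7,7',8,8'-octol (target)
Conditions: H2 (1 atm), Pd(OH)2/C, THF/MeOH (1:1), rt; filtration under argon
Reagents that add atoms: none
Why: Catalytic hydrogenolysis of the six aryl benzyl ethers under neutral conditions should be faster than cleavage of the benzylic C4–O bonds, which needs acid assistance, and frees the polyphenol without acid that would epimerise C4.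

Compound list
1 | 3-fluorocatechol | Oc1cccc(F)c1O | starting material
2 | 1,2-bis(benzyloxy)-3-fluorobenzene | Fc1cccc(OCc2ccccc2)c1OCc1ccccc1 | intermediate
3 | [3,4-bis(benzyloxy)-2-fluorophenyl]lithium | [Li]c1ccc(OCc2ccccc2)c(OCc2ccccc2)c1F | intermediate
4 | methyl 3,4-bis(benzyloxy)-2-fluorobenzoate | COC(=O)c1ccc(OCc2ccccc2)c(OCc2ccccc2)c1F | intermediate
5 | 1,3-dithiane | C1CSCSC1 | starting material
6 | methyl 4-(benzyloxy)benzoate | COC(=O)c1ccc(OCc2ccccc2)cc1 | starting material
7 | 2-lithio-1,3-dithiane | [Li]C1SCCCS1 | intermediate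
8 | [4-(benzyloxy)phenyl](1,3-dithian-2-yl)methanone | O=C(c1ccc(OCc2ccccc2)cc1)C1SCCCS1 | intermediate
9 | (R)-[4-(benzyloxy)phenyl](1,3-dithian-2-yl)methanol | O[C@H](c1ccc(OCc2ccccc2)cc1)C1SCCCS1 | intermediate
10 | O,C-dilithio derivative of 9 | [Li]O[C@H](c1ccc(OCc2ccccc2)cc1)C1([Li])SCCCS1 | intermediate
11 | lithium (R)-alkoxide of [3,4-bis(benzyloxy)-2-fluorophenyl]{2-[[4-(benzyloxy)phenyl](hydroxy)methyl]-1,3-dithian-2-yl}methanone | [Li]O[C@H](c1ccc(OCc2ccccc2)cc1)C1(SCCCS1)C(=O)c1ccc(OCc2ccccc2)c(OCc2ccccc2)c1F | intermediate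
12 | (2R)-7,8-bis(benzyloxy)-2-[4-(benzyloxy)phenyl]spiro[chromane-3,2'-[1,3]dithian]-4-one | O(Cc1ccccc1)c1ccc([C@H]2Oc3c(ccc(OCc4ccccc4)c3OCc3ccccc3)C(=O)C25SCCCS5)cc1 | intermediate
13 | (2R,4R)-7,8-bis(benzyloxy)-2-[4-(benzyloxy)phenyl]spiro[chromane-3,2'-[1,3]dithian]-4-ol | O(Cc1ccccc1)c1ccc([C@H]2Oc3c(ccc(OCc4ccccc4)c3OCc3ccccc3)[C@@H](O)C25SCCCS5)cc1 | intermediate
14 | (2R,4R)-7,8-bis(benzyloxy)-2-[4-(benzyloxy)phenyl]-4-hydroxychroman-3-one | O(Cc1ccccc1)c1ccc([C@H]2Oc3c(ccc(OCc4ccccc4)c3OCc3ccccc3)[C@@H](O)C2=O)cc1 | intermediate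
15 | (2R,3R,4R)-7,8-bis(benzyloxy)-2-[4-(benzyloxy)phenyl]chromane-3,4-diol | O(Cc1ccccc1)c1ccc([C@H]2Oc3c(ccc(OCc4ccccc4)c3OCc3ccccc3)[C@@H](O)[C@H]2O)cc1 | intermediate
16 | (2R,3R,4R)-7,8-bis(benzyloxy)-2-[4-(benzyloxy)phenyl]-6-bromochromane-3,4-diol | O(Cc1ccccc1)c1ccc([C@H]2Oc3c(cc(Br)c(OCc4ccccc4)c3OCc3ccccc3)[C@@H](O)[C@H]2O)cc1 | intermediate
17 | (2R,3R,4S)-7,8-bis(benzyloxy)-2-[4-(benzyloxy)phenyl]-6-bromochromane-3,4-diol | O(Cc1ccccc1)c1ccc([C@H]2Oc3c(cc(Br)c(OCc4ccccc4)c3OCc3ccccc3)[C@H](O)[C@H]2O)cc1 | intermediate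
18 | (2R,3R,4R)-7,8-bis(benzyloxy)-2-[4-(benzyloxy)phenyl]-6-(4,4,5,5-tetramethyl-1,3,2-dioxaborolan-2-yl)chromane-3,4-diol | O(Cc1ccccc1)c1ccc([C@H]2Oc3c(cc(B4OC(C)(C)C(C)(C)O4)c(OCc4ccccc4)c3OCc3ccccc3)[C@@H](O)[C@H]2O)cc1 | intermediate
19 | (2R,2'R,3R,3'R,4R,4'S)-7,7',8,8'-tetrakis(benzyloxy)-2,2'-bis[4-(benzyloxy)phenyl]-[6,6'-bichromane]-3,3',4,4'-tetrol | O(Cc1ccccc1)c1ccc([C@H]2Oc3c(cc(-c4cc5c(c(OCc6ccccc6)c4OCc4ccccc4)O[C@H](c4ccc(OCc6ccccc6)cc4)[C@H](O)[C@H]5O)c(OCc4ccccc4)c3OCc3ccccc3)[C@@H](O)[C@H]2O)cc1 | intermediate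
20 | (2R,2'R,3R,3'R,4R,4'S)-2,2'-bis(4-hydroxyphenyl)-[6,6'-bichromane]-3,3',4,4',7,7',8,8'-octol | Oc1ccc([C@H]2Oc3c(cc(-c4cc5c(c(O)c4O)O[C@H](c4ccc(O)cc4)[C@H](O)[C@H]5O)c(O)c3O)[C@@H](O)[C@H]2O)cc1 | target

Total step count: 13. Longest linear sequence: 10 steps (steps 3, 4, 5, 6, 7, 8, 9, 10, 12, 13; the ring-A branch through steps 1, 2 and 11 is equally long).

Steps most likely to fail

Step 5. The second deprotonation of 9 may be incomplete, and the keto alkoxide 11 may fragment by retro-aldol across C2–C3 before the SNAr closure, which would also erode the C2 configuration. The fallback sets out from 9 and 3 and comes back at 12. Aryllithium 3 is quenched with DMF to give 3,4-bis(benzyloxy)-2-fluorobenzaldehyde F1. The dianion of 9 (n-BuLi, THF) is added to F1 at −78 °C to give [3,4-bis(benzyloxy)-2-fluorophenyl]{2-[(R)-[4-(benzyloxy)phenyl](hydroxy)methyl]-1,3-dithian-2-yl}methanol F2; this dialkoxide carries no ketone and cannot undergo that retro-aldol. KHMDS in DMF at 60 °C should then close ring C by SNAr on the non-activated fluoroarene to give (2R)-7,8-bis(benzyloxy)-2-[4-(benzyloxy)phenyl]spiro[chromane-3,2'-[1,3]dithian]-4-ol F3 as a mixture of C4 epimers, and Swern oxidation should give 12.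

Step 7. S-Alkylation of the hindered spiro dithioketal may be slow, and the liberated hydroxy ketone may epimerise at C2 or C4 or undergo an α-ketol shift. The fallback sets out from 13 and comes back at 15. The C4 hydroxyl is silylated (TBSOTf, 2,6-lutidine, CH2Cl2) to give the 4-O-tert-butyldimethylsilyl ether F4. Hydrolysis with Hg(ClO4)2 and CaCO3 in aqueous THF should give (2R,4R)-7,8-bis(benzyloxy)-2-[4-(benzyloxy)phenyl]-4-(tert-butyldimethylsilyloxy)chroman-3-one F5, which has no free α-hydroxyl. LiBH(s-Bu)3 at −78 °C should give the (2R,3S,4R) 3-alcohol F6, and TBAF in THF should give 15.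

Step 13. The benzylic C4–O bonds may be hydrogenolysed along with the benzyl ethers (over-reduction to flavan-3-ol units). The fallback sets out from 19 and comes back at 20. The four secondary hydroxyls are silylated (TBSOTf, 2,6-lutidine) to give the tetrakis(tert-butyldimethylsilyl) ether F7, whose benzylic silyl ethers should resist hydrogenolysis. H2 over Pd(OH)2/C in EtOAc should give the hexaphenol tetrakis(silyl) ether F8, and TBAF buffered with AcOH in THF at 0 °C under argon should give 20.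

Further compounds
F1 | step 5 | 3,4-bis(benzyloxy)-2-fluorobenzaldehyde | O=Cc1ccc(OCc2ccccc2)c(OCc2ccccc2)c1F
F2 | step 5 | [3,4-bis(benzyloxy)-2-fluorophenyl]{2-[(R)-[4-(benzyloxy)phenyl](hydroxy)methyl]-1,3-dithian-2-yl}methanol (both epimers at the new carbinol) | O[C@H](c1ccc(OCc2ccccc2)cc1)C1(SCCCS1)C(O)c1ccc(OCc2ccccc2)c(OCc2ccccc2)c1F
F3 | step 5 | (2R)-7,8-bis(benzyloxy)-2-[4-(benzyloxy)phenyl]spiro[chromane-3,2'-[1,3]dithian]-4-ol (both C4 epimers) | O(Cc1ccccc1)c1ccc([C@H]2Oc3c(ccc(OCc4ccccc4)c3OCc3ccccc3)C(O)C25SCCCS5)cc1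
F4 | step 7 | (2R,4R)-7,8-bis(benzyloxy)-2-[4-(benzyloxy)phenyl]-4-(tert-butyldimethylsilyloxy)spiro[chromane-3,2'-[1,3]dithiane] | O(Cc1ccccc1)c1ccc([C@H]2Oc3c(ccc(OCc4ccccc4)c3OCc3ccccc3)[C@@H](O[Si](C)(C)C(C)(C)C)C25SCCCS5)cc1
F5 | step 7 | (2R,4R)-7,8-bis(benzyloxy)-2-[4-(benzyloxy)phenyl]-4-(tert-butyldimethylsilyloxy)chroman-3-one | O(Cc1ccccc1)c1ccc([C@H]2Oc3c(ccc(OCc4ccccc4)c3OCc3ccccc3)[C@@H](O[Si](C)(C)C(C)(C)C)C2=O)cc1
F6 | step 7 | (2R,3S,4R)-7,8-bis(benzyloxy)-2-[4-(benzyloxy)phenyl]-4-(tert-butyldimethylsilyloxy)chroman-3-ol | O(Cc1ccccc1)c1ccc([C@H]2Oc3c(ccc(OCc4ccccc4)c3OCc3ccccc3)[C@@H](O[Si](C)(C)C(C)(C)C)[C@H]2O)cc1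
F7 | step 13 | 3,3',4,4'-tetrakis-O-(tert-butyldimethylsilyl) ether of 19 | O(Cc1ccccc1)c1ccc([C@H]2Oc3c(cc(-c4cc5c(c(OCc6ccccc6)c4OCc4ccccc4)O[C@H](c4ccc(OCc6ccccc6)cc4)[C@H](O[Si](C)(C)C(C)(C)C)[C@H]5O[Si](C)(C)C(C)(C)C)c(OCc4ccccc4)c3OCc3ccccc3)[C@@H](O[Si](C)(C)C(C)(C)C)[C@H]2O[Si](C)(C)C(C)(C)C)cc1
F8 | step 13 | 3,3',4,4'-tetrakis-O-(tert-butyldimethylsilyl) ether of 20 | Oc1ccc([C@H]2Oc3c(cc(-c4cc5c(c(O)c4O)O[C@H](c4ccc(O)cc4)[C@H](O[Si](C)(C)C(C)(C)C)[C@H]5O[Si](C)(C)C(C)(C)C)c(O)c3O)[C@@H](O[Si](C)(C)C(C)(C)C)[C@H]2O[Si](C)(C)C(C)(C)C)cc1
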